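**Retrosynthetic overview**
- Feature: in ring A (2-hydroxy-5-methoxy-6-methyl-1,4-quinone) and ring B (2,5-dihydroxy-6-methyl-1,4-quinone) the chain-bearing carbon is para to the C-methyl carbon, and both neighbours of the C-methyl carbon carry oxygen. Each ring is thus a 2-methyl-5-alkylresorcinol with two further oxygens beside the chain, and such a resorcinol is a folded 4-methyl-3,5,7-triketo ester.
- End game: target ⇐ aryl acetates (methanolysis, air) ⇐ Thiele–Winter acetoxylation ⇐ bis-quinone ⇐ (KSO3)2NO oxidation of the mono-methyl ether of the bis-resorcinol. The single O-methylation is the only desymmetrising step.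
- Ring formation: both benzene rings close in one operation by twofold C2→C7 aldol aromatisation of a bis(3,5,7-triketo ester) to the bis-resorcylate. The ester groups are then removed by saponification and decarboxylation; rings A and B are identical until the methylation.
- Precursor: bis(triketo ester) ⇐ trianion of methyl 4-methyl-3,5-dioxohexanoate (from 3-methylpentane-2,4-dione and dimethyl carbonate) + bis-Weinreb amide of hexadecanedioic acid. The two carboxyl carbons of the diacid become the chain-bearing ring carbons.

Key step: step 4

Remark: the target has no stereocentre; the linker is read as fourteen CH2 groups; polycarbonyl compounds are drawn as keto forms and the quinones as the tautomers of the target SMILES.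

**Step 1**
Reactants: 1 3-methylpentane-2,4-dione; 2 dimethyl carbonate
Product: 3 methyl 4-methyl-3,5-dioxohexanoate
Conditions: LiN(iPr)2 (3.1 equiv), THF, −78 to 0 °C; then 2, −78 °C to rt; aq. HCl
Reagents that add atoms: none
Why: Claisen-type C-acylation of a β-diketone 1,3-dianion, in which the terminal carbanion (formed last, most nucleophilic) attacks dimethyl carbonate and the extra equivalent of base takes up the more acidic diketo ester as it forms.

**Step 2**
Reactants: 4 hexadecanedioic acid
Product: 6 N1,N16-dimethoxy-N1,N16-dimethylhexadecanediamide, via hexadecanedioyl bis-imidazolide 5 (not isolated)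
Conditions: CDI (2.2 equiv), THF, 40 °C; then MeNH(OMe)·HCl (2.4 equiv), rt
Reagents that add atoms: N,O-dimethylhydroxylamine hydrochloride, CNOC.Cl; 1,1'-carbonyldiimidazole, O=C(n1ccnc1)n1ccnc1 (gives the imidazolyl groups of 5, none of its atoms remain in 6)
Why: Activation of both carboxyl groups as acyl imidazolides followed by aminolysis (Weinreb amide formation) is a reliable one-pot amidation that leaves the fourteen CH2 groups untouched.

**Step 3**
Reactants: 3 methyl 4-methyl-3,5-dioxohexanoate; 6 N1,N16-dimethoxy-N1,N16-dimethylhexadecanediamide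
Product: 7 dimethyl 4,25-dimethyl-3,5,7,22,24,26-hexaoxooctacosanedioate
Conditions: 3 (2.4 equiv), LiN(iPr)2 (7.2 equiv), THF, −78 to 0 °C; then 6 (1 equiv), −78 to 0 °C; AcOH, −78 °C
Reagents that add atoms: none
Why: Polyanion acylation, in which the terminal C6 carbanion of the trianion of 3 (the last-formed and most reactive site) adds to each Weinreb amide, and the chelated tetrahedral adduct should persist until the quench, so that no over-addition occurs and the acidic triketo ester is not released to consume further trianion.

**Step 4**
Reactants: 7 dimethyl 4,25-dimethyl-3,5,7,22,24,26-hexaoxooctacosanedioate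
Product: 9 dimethyl 6,6'-(tetradecane-1,14-diyl)bis(2,4-dihydroxy-3-methylbenzoate), via twofold aldol adduct 8 (not isolated)
Conditions: KOH (0.5 M aq.), THF, Ar, 0 °C to rt; then 1 M HCl, 0 °C
Reagents that add atoms: none
Why: Hydroxide turns each terminus into a polyenolate in which C2 (numbered from the ester carbon) is nucleophilic as the β-keto ester enolate and attacks the C7 ketone; the tertiary aldolate 8 loses water by E1cB and the two ring ketones enolise, so aromatisation makes each closure irreversible. This is the base-promoted aldol cyclisation of 3,5,7-triketo esters to β-resorcylates, a reaction type also known for C4-substituted substrates. Each ring closes 6-exo-trig on the C7 carbonyl through the ester-enolate form, that is 6-(enolexo)-exo-trig, a favoured mode, and the two termini, separated by fourteen CH2 groups, react independently. No stereocentre is set, since the carbinol and methine centres of 8 are transient and all become sp2. The step needs C-attack on the ketone to win over attack on the ester (Claisen closure of C6 onto C1 to an acylphloroglucinol, or lactonisation of the C5 enol oxygen to a 2-pyranone); in aqueous KOH the ester belongs to a deprotonated β-keto ester and is deactivated as an electrophile, no chelating divalent cation or dehydrating acid is present, and C4 keeps one hydrogen for the final enolisation.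

**Step 5**
Reactants: 9 dimethyl 6,6'-(tetradecane-1,14-diyl)bis(2,4-dihydroxy-3-methylbenzoate)
Product: 11 5,5'-(tetradecane-1,14-diyl)bis(2-methylbenzene-1,3-diol), via bis-resorcylic diacid 10 (not isolated)
Conditions: KOH, H2O/ethylene glycol, 120 °C, Ar; then aq. HCl, 80 °C
Reagents that add atoms: water, O (its oxygen is in the carboxyl groups of 10 and leaves as CO2; only hydrogen remains in 11)
Why: Saponification of the hindered o-hydroxybenzoate followed by protodecarboxylation of the β-resorcylic acid, which proceeds by ipso-protonation of a carbon ortho and para to hydroxyl groups, the same reaction that turns orsellinates into orcinols.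

**Step 6**
Reactants: 11 5,5'-(tetradecane-1,14-diyl)bis(2-methylbenzene-1,3-diol)
Product: 12 5-[14-(3-hydroxy-5-methoxy-4-methylphenyl)tetradecyl]-2-methylbenzene-1,3-diol
Conditions: MeI (0.8 equiv), K2CO3 (1 equiv), acetone, 40 °C, Ar; chromatography, recovered 11 recycled
Reagents that add atoms: iodomethane, CI
Why: Williamson etherification with substoichiometric MeI is statistical, but since all four hydroxyl groups are symmetry-equivalent only one mono-ether can form, and stopping at partial conversion should allow 12 to be separated from recovered 11 and from more highly methylated by-products.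

**Step 7**
Reactants: 12 5-[14-(3-hydroxy-5-methoxy-4-methylphenyl)tetradecyl]-2-methylbenzene-1,3-diol
Product: 13 3-hydroxy-5-[14-(5-methoxy-4-methyl-3,6-dioxocyclohexa-1,4-dien-1-yl)tetradecyl]-2-methylcyclohexa-2,5-diene-1,4-dione
Conditions: (KSO3)2NO (6 equiv), KH2PO4, H2O/CH2Cl2, methyltrioctylammonium chloride (cat.), rt
Reagents that add atoms: potassium nitrosodisulfonate, [K+].[K+].[O-]S(=O)(=O)N([O])S(=O)(=O)[O-]
Why: Teuber oxidation by the nitrosodisulfonate radical should convert the ring A phenol, whose para position (between the OMe carbon and the chain carbon) is free, into the methoxy-p-quinone and the ring B resorcinol, at the equivalent position para to one hydroxyl, into the 2-hydroxy-p-quinone, the pattern known for orcinol and its monomethyl ether.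

**Step 8**
Reactants: 13 3-hydroxy-5-[14-(5-methoxy-4-methyl-3,6-dioxocyclohexa-1,4-dien-1-yl)tetradecyl]-2-methylcyclohexa-2,5-diene-1,4-dione
Product: 14 3-[14-(2,3,6-triacetoxy-5-methoxy-4-methylphenyl)tetradecyl]-6-methylbenzene-1,2,4,5-tetrayl tetraacetate
Conditions: Ac2O, H2SO4 (cat.), rt to 45 °C
Reagents that add atoms: acetic anhydride, CC(=O)OC(C)=O
Why: Thiele–Winter acetoxylation, in which acid-catalysed conjugate addition of acetate to the only unsubstituted ring carbon of each quinone (next to the chain carbon) is followed by enolisation and O-acetylation, the ring B hydroxyl being acetylated first; trisubstituted hydroxy- and methoxy-p-quinones are known substrates and no regiochemical choice exists.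

**Step 9**
Reactants: 14 3-[14-(2,3,6-triacetoxy-5-methoxy-4-methylphenyl)tetradecyl]-6-methylbenzene-1,2,4,5-tetrayl tetraacetate
Product: 16 2,5-dihydroxy-3-[14-(2-hydroxy-5-methoxy-4-methyl-3,6-dioxocyclohexa-1,4-dien-1-yl)tetradecyl]-6-methylcyclohexa-2,5-diene-1,4-dione, via hexahydroxy bis-hydroquinone 15 (not isolated)
Conditions: K2CO3, MeOH/THF (degassed), Ar, 0 °C to rt; then O2 (air), rt; then 1 M HCl
Reagents that add atoms: none
Why: Base-catalysed transesterification of the seven aryl acetates should give the air-sensitive hydroxyhydroquinones 15, whose phenolates are autoxidised by O2 to the hydroxy-p-quinones, while the ring A methoxy group survives because methoxide exchange at this vinylogous ester is degenerate and both hydroxyquinones remain unreactive anions until acidification.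

**Compound list**
1 | 3-methylpentane-2,4-dione | CC(=O)C(C)C(C)=O | starting material
2 | dimethyl carbonate | COC(=O)OC | starting material
3 | methyl 4-methyl-3,5-dioxohexanoate | COC(=O)CC(=O)C(C)C(C)=O | intermediate
4 | hexadecanedioic acid | OC(=O)CCCCCCCCCCCCCCC(=O)O | starting material
5 | 1,16-di(1H-imidazol-1-yl)hexadecane-1,16-dione (not isolated) | O=C(n1ccnc1)CCCCCCCCCCCCCCC(=O)n1ccnc1 | intermediate
6 | N1,N16-dimethoxy-N1,N16-dimethylhexadecanediamide | CON(C)C(=O)CCCCCCCCCCCCCCC(=O)N(C)OC | intermediate
7 | dimethyl 4,25-dimethyl-3,5,7,22,24,26-hexaoxooctacosanedioate (keto form) | COC(=O)CC(=O)C(C)C(=O)CC(=O)CCCCCCCCCCCCCCC(=O)CC(=O)C(C)C(=O)CC(=O)OC | intermediate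
8 | dimethyl 2,2'-(tetradecane-1,14-diyl)bis(2-hydroxy-5-methyl-4,6-dioxocyclohexane-1-carboxylate), mixture of stereoisomers (not isolated) | COC(=O)C1C(=O)C(C)C(=O)CC1(O)CCCCCCCCCCCCCCC1(O)CC(=O)C(C)C(=O)C1C(=O)OC | intermediate
9 | dimethyl 6,6'-(tetradecane-1,14-diyl)bis(2,4-dihydroxy-3-methylbenzoate) | COC(=O)c1c(O)c(C)c(O)cc1CCCCCCCCCCCCCCc1cc(O)c(C)c(O)c1C(=O)OC | intermediate
10 | 6,6'-(tetradecane-1,14-diyl)bis(2,4-dihydroxy-3-methylbenzoic acid) (not isolated) | OC(=O)c1c(O)c(C)c(O)cc1CCCCCCCCCCCCCCc1cc(O)c(C)c(O)c1C(=O)O | intermediate
11 | 5,5'-(tetradecane-1,14-diyl)bis(2-methylbenzene-1,3-diol) | Cc1c(O)cc(CCCCCCCCCCCCCCc2cc(O)c(C)c(O)c2)cc1O | intermediate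
12 | 5-[14-(3-hydroxy-5-methoxy-4-methylphenyl)tetradecyl]-2-methylbenzene-1,3-diol | COc1cc(CCCCCCCCCCCCCCc2cc(O)c(C)c(O)c2)cc(O)c1C | intermediate
13 | 3-hydroxy-5-[14-(5-methoxy-4-methyl-3,6-dioxocyclohexa-1,4-dien-1-yl)tetradecyl]-2-methylcyclohexa-2,5-diene-1,4-dione | COC1=C(C)C(=O)C=C(CCCCCCCCCCCCCCC2=CC(=O)C(C)=C(O)C2=O)C1=O | intermediate
14 | 3-[14-(2,3,6-triacetoxy-5-methoxy-4-methylphenyl)tetradecyl]-6-methylbenzene-1,2,4,5-tetrayl tetraacetate | COc1c(C)c(OC(C)=O)c(OC(C)=O)c(CCCCCCCCCCCCCCc2c(OC(C)=O)c(OC(C)=O)c(C)c(OC(C)=O)c2OC(C)=O)c1OC(C)=O | intermediate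
15 | 3-[14-(2,3,6-trihydroxy-5-methoxy-4-methylphenyl)tetradecyl]-6-methylbenzene-1,2,4,5-tetrol (not isolated) | COc1c(C)c(O)c(O)c(CCCCCCCCCCCCCCc2c(O)c(O)c(C)c(O)c2O)c1O | intermediate
16 | 2,5-dihydroxy-3-[14-(2-hydroxy-5-methoxy-4-methyl-3,6-dioxocyclohexa-1,4-dien-1-yl)tetradecyl]-6-methylcyclohexa-2,5-diene-1,4-dione | COC1=C(C)C(=O)C(O)=C(CCCCCCCCCCCCCCC2=C(O)C(=O)C(C)=C(O)C2=O)C1=O | target

**Step count**
Total steps: 9. Longest linear sequence: 8 steps (steps 1, 3, 4, 5, 6, 7, 8, 9; the branch through step 2 is equally long).

**Steps most likely to fail**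

Step 3. The twofold acylation may stop halfway: after the first addition the chain carries a lithium polyanion that can precipitate or pass a proton to fresh trianion, so mono-acylated material and recovered 3 would result. The fallback reverses the order of the two C–C bond formations; it sets out from 1 and 6 and returns at 7. The dianion of 1 (LiN(iPr)2, THF) is acylated at its terminal carbanion by 6 to give 3,24-dimethylhexacosane-2,4,6,21,23,25-hexaone F1. F1 is then converted into its twofold trianion, in which the terminal methyl groups should be deprotonated in preference to the chain CH2 groups, and carboxylated at both ends with dimethyl carbonate 2 to give 7.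

Step 4. At one or both termini the ester carbonyl may be attacked instead of the C7 ketone (Claisen closure or lactonisation), or hydroxide may cleave a β-diketone unit, giving mixed or truncated ring systems. The fallback uses an ester that cannot serve as an electrophile; it sets out from 1 and 6 and returns at 11. The dianion of 1 is carboxylated with di-tert-butyl dicarbonate to tert-butyl 4-methyl-3,5-dioxohexanoate F2. The trianion of F2 is acylated by 6 as in step 3 to give di-tert-butyl 4,25-dimethyl-3,5,7,22,24,26-hexaoxooctacosanedioate F3. F3 is cyclised with aqueous KOH/THF to di-tert-butyl 6,6'-(tetradecane-1,14-diyl)bis(2,4-dihydroxy-3-methylbenzoate) F4. TsOH (cat.) in refluxing toluene then expels 2-methylpropene, and the diacid 10 so formed decarboxylates to 11.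

Step 8. Conjugate addition of acetate to the trisubstituted, donor-substituted quinones may be too slow, so that acid-mediated decomposition overtakes the reaction before both rings are acetoxylated. The fallback replaces the acid-catalysed addition by nucleophilic epoxidation and rearrangement; it sets out from 13 and returns at 16, making step 9 unnecessary. H2O2/Na2CO3 in aqueous THF at 0 °C should epoxidise only the chain-bearing C=C bond of each ring, because the OMe- and OH-bearing double bonds are vinylogous ester or acid units; ring B reacts as its anion and is expected to be the slower ring. This gives 3-hydroxy-1-[14-(3-methoxy-4-methyl-2,5-dioxo-7-oxabicyclo[4.1.0]hept-3-en-1-yl)tetradecyl]-4-methyl-7-oxabicyclo[4.1.0]hept-3-ene-2,5-dione F5. Brief treatment of F5 with cold concentrated H2SO4 (or SiO2/Et3N) opens each epoxide to the hydroxyquinone, as in the classical route from 2-methylnaphthoquinone oxide to 2-hydroxy-3-methylnaphthoquinone, and gives 16.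

**Further compounds**
F1 | step 3 | 3,24-dimethylhexacosane-2,4,6,21,23,25-hexaone | CC(=O)C(C)C(=O)CC(=O)CCCCCCCCCCCCCCC(=O)CC(=O)C(C)C(C)=O
F2 | step 4 | tert-butyl 4-methyl-3,5-dioxohexanoate | CC(=O)C(C)C(=O)CC(=O)OC(C)(C)C
F3 | step 4 | di-tert-butyl 4,25-dimethyl-3,5,7,22,24,26-hexaoxooctacosanedioate | CC(C)(C)OC(=O)CC(=O)C(C)C(=O)CC(=O)CCCCCCCCCCCCCCC(=O)CC(=O)C(C)C(=O)CC(=O)OC(C)(C)C
F4 | step 4 | di-tert-butyl 6,6'-(tetradecane-1,14-diyl)bis(2,4-dihydroxy-3-methylbenzoate) | CC(C)(C)OC(=O)c1c(O)c(C)c(O)cc1CCCCCCCCCCCCCCc1cc(O)c(C)c(O)c1C(=O)OC(C)(C)C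
F5 | step 8 | 3-hydroxy-1-[14-(3-methoxy-4-methyl-2,5-dioxo-7-oxabicyclo[4.1.0]hept-3-en-1-yl)tetradecyl]-4-methyl-7-oxabicyclo[4.1.0]hept-3-ene-2,5-dione, mixture of stereoisomers | COC1=C(C)C(=O)C2OC2(CCCCCCCCCCCCCCC23OC2C(=O)C(C)=C(O)C3=O)C1=O
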